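Numbering: oxolane O1, C2 (ring A), C3 (bears C9, the CH2OH carbon), C4 (bears the carbinol carbon C-alpha with ring B), C5. The ring is cut at O1–C2 and C2–C3: C2 is an aldehyde carbon slipped between an alcohol oxygen and the gamma-carbon of an allylsilane. This exploits that O1, C5, C4 and C3 make up a but-3-en-1-ol unit once C3–C9 is drawn as C=C, and that rings A and B are the same guaiacyl group, so a single silylated vanillin supplies both. The key step closes the only new ring, attaches ring A and sets C2 and C3 in one operation. Its precursor is a (Z)-5-silylpent-3-en-1-ol branched at the future C4.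

Key step: step 8

Assumption: the SEGPHOS antipode written in step 2 is taken to be the one that delivers the (1S,2R) diol; should the sense of induction be the reverse, its mirror image is used and nothing else changes.

Abbreviations: ArT = 3-methoxy-4-(triisopropylsilyloxy)phenyl; TBS = tert-butyldimethylsilyl; TIPS = triisopropylsilyl; TMS = trimethylsilyl.

Step 1
Reactants: 1 vanillin
Product: 2 3-methoxy-4-(triisopropylsilyloxy)benzaldehyde (O-TIPS vanillin)
Conditions: TIPSCl, imidazole, DMF, 0 °C to rt
Reagents that add atoms: triisopropylsilyl chloride, CC(C)[Si](Cl)(C(C)C)C(C)C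
Why: Imidazole-mediated silylation of the phenol (silyl ether formation) leaves the aldehyde free, and the bulky triisopropylsilyl aryl ether is chosen because it should outlast the weak base, the ylide, ozone and the silyl triflate used later.

Step 2
Reactants: 2 O-TIPS vanillin; 3 racemic 4-vinyl-1,3-dioxolan-2-one
Product: 4 (1S,2R)-1-ArT-2-vinylpropane-1,3-diol (anti)
Conditions: [Ir(cod)Cl]2 (2.5 mol %), (S)-SEGPHOS (5 mol %), 4-cyano-3-nitrobenzoic acid (10 mol %), K3PO4 (5 mol %), 2-propanol (2 equiv), THF, 60 °C
Reagents that add atoms: none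
Why: Iridium-catalysed transfer-hydrogenative carbonyl (hydroxymethyl)allylation (Krische allylation): ionisation of the vinyl carbonate with loss of CO2 erases the stereocentre of racemic 3, 2-propanol serves as the terminal reductant, and the (E)-sigma-allyl iridium species adds to the aldehyde through a closed chair so that the chiral bisphosphine sets C-alpha (S) and C4 (R) together as the anti pair.

Step 3
Reactants: 4 anti diol
Product: 5 bis-TBS ether of 4 (primary and benzylic oxygens silylated)
Conditions: TBSOTf (2.5 equiv), 2,6-lutidine, CH2Cl2, -78 to 0 °C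
Reagents that add atoms: tert-butyldimethylsilyl triflate, CC(C)(C)[Si](C)(C)OS(=O)(=O)C(F)(F)F
Why: Silyl triflate with a hindered pyridine base silylates the primary and the hindered benzylic hydroxyl in one operation (silyl ether formation) under conditions too basic to ionise the electron-rich benzylic position, and no stereocentre is touched.

Step 4
Reactants: 5 bis-TBS alkene
Product: 7 (2R,3S)-3-ArT-3-(TBSO)-2-[(TBSO)methyl]propanal, via ozonide 6 (not isolated)
Conditions: O3, CH2Cl2, -78 °C (Sudan red 7B end point); PPh3, -78 °C to rt; used without delay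
Reagents that add atoms: ozone, [O-][O+]=O
Why: Ozonolysis with phosphine work-up: the monosubstituted alkene consumes ozone far faster than the silylated guaiacyl ring when the addition is stopped at the indicator end point, and the cold neutral reduction of ozonide 6 should leave the alpha stereocentre (C4) of the aldehyde intact.

Step 5
Reactants: 8 methyltriphenylphosphonium bromide; 9 (iodomethyl)trimethylsilane
Product: 11 [2-(trimethylsilyl)ethyl]triphenylphosphonium iodide, via methylenetriphenylphosphorane 10 (not isolated)
Conditions: n-BuLi (1.0 equiv), THF, 0 °C to rt; then 9, rt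
Reagents that add atoms: none
Why: C-Alkylation of a non-stabilised phosphorus ylide by the reactive primary iodide (SN2) is the standard entry to this beta-silyl phosphonium salt, which precipitates from THF and is thereby protected from deprotonation by unreacted ylide.

Step 6
Reactants: 7 aldehyde; 11 beta-silyl phosphonium iodide
Product: 13 (Z)-allylsilane with all three oxygens silylated, via silyl ylide 12 (not isolated)
Conditions: 11, KN(SiMe3)2, THF, 0 °C; then 7, -78 °C to rt
Reagents that add atoms: none
Why: Wittig olefination with a non-stabilised ylide under lithium-free conditions at low temperature should pass through the cis-oxaphosphetane to the (Z)-alkene, and carbonyl addition is expected to outrun enolisation or beta-elimination so that C4 keeps its configuration.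

Step 7
Reactants: 13 fully silylated (Z)-allylsilane
Product: 14 (2R,3Z)-2-[(S)-ArT(TBSO)methyl]-5-(trimethylsilyl)pent-3-en-1-ol
Conditions: HF·pyridine, pyridine, THF, 0 °C
Reagents that add atoms: none
Why: Selective desilylation: pyridine-buffered HF·pyridine removes the unhindered primary silyl ether well before the hindered secondary benzylic one or the aryl triisopropylsilyl ethers, and in a non-nucleophilic solvent it is too weakly acidic to protodesilylate the allylsilane or solvolyse the benzylic ether.

Step 8
Reactants: 14 hydroxy (Z)-allylsilane; 2 O-TIPS vanillin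
Product: 17 (2S,3R,4R)-2-ArT-4-[(S)-ArT(TBSO)methyl]-3-vinyloxolane (2,3-cis and 3,4-trans), via trimethylsilyl ether 15 (not isolated), via oxocarbenium triflate 16 (not isolated)
Conditions: TMSOTf (1.05 equiv), 2,6-di-tert-butyl-4-methylpyridine (1.05 equiv), CH2Cl2, -78 °C; then 2 (1.1 equiv), TMSOTf (0.15 equiv), -78 °C; Et3N quench at -78 °C
Reagents that add atoms: none
Why: The trimethylsilyl ether 15 adds to the TMSOTf-activated aldehyde and loses hexamethyldisiloxane to give the (E)-oxocarbenium ion 16 on O1; the gamma-carbon of the allylsilane (C3) then attacks C2 anti to silicon and the beta-silyl cation at C9 collapses to the vinyl group, returning TMSOTf. This is an intramolecular silyl-modified Sakurai (Prins-type) condensation, the known way from 5-silylpent-3-en-1-ols and aldehydes to 2-substituted 3-vinyloxolanes. The oxolane closes by C2–C3 bond formation in a 5-endo-trig mode with respect to C2=O1+ (exo with respect to C3=C9), and attack through C9 to a six-membered ring is excluded because only attack at C3 places the cation beta to silicon. C3 is controlled by allylic 1,3-strain: the Z-CH2SiMe3 terminus holds H4 in the alkene plane, C5 must lie on the attacked face, so the C-alpha branch sits on the far face and C9 ends trans to it. C2 is controlled by the E geometry of the oxocarbenium together with the Z geometry of the alkene: in the envelope transition state C3=C9 lies synclinal to C2=O1+ with the CH2SiMe3 group over the lone-pair side of O1 and not pressed against C2–H, which should place aryl and C9 cis. The step needs the kinetic 2,3-cis product without ionising either benzylic C–O bond; little free TMSOTf at -78 °C, the cold amine quench, the non-enolisable aldehyde and the silyl cap on the C-alpha oxygen (so that only O1 can carry the cation) are meant to secure this.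

Step 9
Reactants: 17 vinyl oxolane
Product: 19 [(2S,3S,4R)-2-ArT-4-[(S)-ArT(TBSO)methyl]oxolan-3-yl]methanol, via ozonide 18 (not isolated)
Conditions: O3, CH2Cl2, -78 °C (Sudan red 7B end point); then NaBH4, MeOH, -78 to 0 °C
Reagents that add atoms: ozone, [O-][O+]=O
Why: Reductive ozonolysis (ozonide formation, then hydride reduction in the same flask) turns the vinyl group into the C9 hydroxymethyl group, the formyl stage at C3 being reduced as soon as it forms so that it should not epimerise towards the 2,3-trans series.

Step 10
Reactants: 19 silylated target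
Product: 20 target, 4-[(2S,3S,4R)-4-[(S)-hydroxy(4-hydroxy-3-methoxyphenyl)methyl]-3-(hydroxymethyl)oxolan-2-yl]-2-methoxyphenol
Conditions: Bu4NF, AcOH (1:1, excess), THF, 0 °C to rt
Reagents that add atoms: none
Why: Fluoride-induced cleavage of all three silyl ethers (global desilylation), buffered with acetic acid so that the freed phenols stay protonated and cannot open the benzylic C2–O1 bond through a quinone methide, which should preserve the 2,3-cis configuration.

Compound list
1 | vanillin (4-hydroxy-3-methoxybenzaldehyde) | COc1cc(C=O)ccc1O | starting material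
2 | 3-methoxy-4-(triisopropylsilyloxy)benzaldehyde | COc1cc(C=O)ccc1O[Si](C(C)C)(C(C)C)C(C)C | intermediate
3 | racemic 4-vinyl-1,3-dioxolan-2-one | C=CC1COC(=O)O1 | starting material
4 | (1S,2R)-1-ArT-2-vinylpropane-1,3-diol (anti) | COc1cc([C@@H](O)[C@H](C=C)CO)ccc1O[Si](C(C)C)(C(C)C)C(C)C | intermediate
5 | (1S,2R)-1-ArT-1,3-bis(TBSO)-2-vinylpropane | COc1cc([C@@H](O[Si](C)(C)C(C)(C)C)[C@H](C=C)CO[Si](C)(C)C(C)(C)C)ccc1O[Si](C(C)C)(C(C)C)C(C)C | intermediate
6 | ozonide of 5 (1,2,4-trioxolane in place of the vinyl group, both epimers at the trioxolane carbon) | COc1cc([C@@H](O[Si](C)(C)C(C)(C)C)[C@H](C2OCOO2)CO[Si](C)(C)C(C)(C)C)ccc1O[Si](C(C)C)(C(C)C)C(C)C | intermediate (not isolated)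
7 | (2R,3S)-3-ArT-3-(TBSO)-2-[(TBSO)methyl]propanal | COc1cc([C@@H](O[Si](C)(C)C(C)(C)C)[C@H](C=O)CO[Si](C)(C)C(C)(C)C)ccc1O[Si](C(C)C)(C(C)C)C(C)C | intermediate
8 | methyltriphenylphosphonium bromide | C[P+](c1ccccc1)(c1ccccc1)c1ccccc1.[Br-] | starting material
9 | (iodomethyl)trimethylsilane | C[Si](C)(C)CI | starting material
10 | methylenetriphenylphosphorane | C=P(c1ccccc1)(c1ccccc1)c1ccccc1 | intermediate (not isolated)
11 | [2-(trimethylsilyl)ethyl]triphenylphosphonium iodide | C[Si](C)(C)CC[P+](c1ccccc1)(c1ccccc1)c1ccccc1.[I-] | intermediate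
12 | [2-(trimethylsilyl)ethylidene]triphenylphosphorane | C[Si](C)(C)CC=P(c1ccccc1)(c1ccccc1)c1ccccc1 | intermediate (not isolated)
13 | TBS ether of (2R,3Z)-2-[(S)-ArT(TBSO)methyl]-5-(trimethylsilyl)pent-3-en-1-ol | COc1cc([C@@H](O[Si](C)(C)C(C)(C)C)[C@H](/C=C\C[Si](C)(C)C)CO[Si](C)(C)C(C)(C)C)ccc1O[Si](C(C)C)(C(C)C)C(C)C | intermediate
14 | (2R,3Z)-2-[(S)-ArT(TBSO)methyl]-5-(trimethylsilyl)pent-3-en-1-ol | COc1cc([C@@H](O[Si](C)(C)C(C)(C)C)[C@H](/C=C\C[Si](C)(C)C)CO)ccc1O[Si](C(C)C)(C(C)C)C(C)C | intermediate
15 | trimethylsilyl ether of 14 | COc1cc([C@@H](O[Si](C)(C)C(C)(C)C)[C@H](/C=C\C[Si](C)(C)C)CO[Si](C)(C)C)ccc1O[Si](C(C)C)(C(C)C)C(C)C | intermediate (not isolated)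
16 | (E)-oxocarbenium triflate from 15 and 2 (ArT–CH=O+–C5) | COc1cc([C@@H](O[Si](C)(C)C(C)(C)C)[C@H](/C=C\C[Si](C)(C)C)C/[O+]=C/c2ccc(O[Si](C(C)C)(C(C)C)C(C)C)c(OC)c2)ccc1O[Si](C(C)C)(C(C)C)C(C)C.[O-]S(=O)(=O)C(F)(F)F | intermediate (not isolated)
17 | (2S,3R,4R)-2-ArT-4-[(S)-ArT(TBSO)methyl]-3-vinyloxolane | COc1cc([C@@H](O[Si](C)(C)C(C)(C)C)[C@H]2CO[C@H](c3ccc(O[Si](C(C)C)(C(C)C)C(C)C)c(OC)c3)[C@@H]2C=C)ccc1O[Si](C(C)C)(C(C)C)C(C)C | intermediate
18 | ozonide of 17 (1,2,4-trioxolane on C3, both epimers at the trioxolane carbon) | COc1cc([C@@H](O[Si](C)(C)C(C)(C)C)[C@H]2CO[C@H](c3ccc(O[Si](C(C)C)(C(C)C)C(C)C)c(OC)c3)[C@@H]2C4OCOO4)ccc1O[Si](C(C)C)(C(C)C)C(C)C | intermediate (not isolated)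
19 | [(2S,3S,4R)-2-ArT-4-[(S)-ArT(TBSO)methyl]oxolan-3-yl]methanol (same spatial arrangement as 17; the C3 descriptor changes by priority only) | COc1cc([C@@H](O[Si](C)(C)C(C)(C)C)[C@H]2CO[C@H](c3ccc(O[Si](C(C)C)(C(C)C)C(C)C)c(OC)c3)[C@@H]2CO)ccc1O[Si](C(C)C)(C(C)C)C(C)C | intermediate
20 | 4-[(2S,3S,4R)-4-[(S)-hydroxy(4-hydroxy-3-methoxyphenyl)methyl]-3-(hydroxymethyl)oxolan-2-yl]-2-methoxyphenol | COc1cc([C@@H](O)[C@H]2CO[C@H](c3ccc(O)c(OC)c3)[C@@H]2CO)ccc1O | target

Total step count: 10
Longest linear sequence: 9 steps (steps 1, 2, 3, 4, 6, 7, 8, 9, 10 from vanillin; step 5 is the side branch)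

Steps most likely to fail

1. Step 8. Three processes may go wrong. The benzylic C2–O1 bond may reionise, so that the kinetic 2,3-cis ring drifts to the trans series. The silylated benzylic C-alpha position may ionise under the Lewis acid. The face selectivity at C2 may be incomplete.

2. Step 6. The alpha-branched aldehyde may enolise in the basic ylide medium and lose its C4 configuration, silanolate may be lost by beta-elimination, or the Z selectivity may be incomplete. The fallback avoids both the aldehyde and the base. It sets out from 5 and uses a Z-selective cross-metathesis with allyltrimethylsilane, which should give 13 directly. The catalyst is the Z-selective Grubbs catalyst, in which ruthenium is chelated by a cyclometalated N-adamantyl N-heterocyclic carbene and carries a nitrato ligand (THF, 35 °C, ethene swept out). No compound outside the list is made (none F0), and the route is rejoined at 13.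

3. Step 9. Ozone may attack the two electron-rich silylated guaiacyl rings, and C3 may epimerise if the formyl stage lives too long. The fallback replaces ozone by a staged Lemieux–Johnson-type cleavage and sets out from 17. Dihydroxylation (OsO4 cat., N-methylmorpholine N-oxide, acetone–water) should give the vicinal diol F1. Periodate cleavage (NaIO4, THF–pH 7 buffer, 0 °C) should give the aldehyde F2, which is reduced at once (NaBH4, MeOH, 0 °C). The route is rejoined at 19.

Further compounds
F0 | step 6 | none | none
F1 | step 9 | vicinal diol from 17 (1,2-dihydroxyethyl group on C3, both epimers at the new carbinol) | COc1cc([C@@H](O[Si](C)(C)C(C)(C)C)[C@H]2CO[C@H](c3ccc(O[Si](C(C)C)(C(C)C)C(C)C)c(OC)c3)[C@@H]2C(O)CO)ccc1O[Si](C(C)C)(C(C)C)C(C)C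
F2 | step 9 | aldehyde (formyl group on C3 of the 2,3-cis-3,4-trans oxolane) | COc1cc([C@@H](O[Si](C)(C)C(C)(C)C)[C@H]2CO[C@H](c3ccc(O[Si](C(C)C)(C(C)C)C(C)C)c(OC)c3)[C@@H]2C=O)ccc1O[Si](C(C)C)(C(C)C)C(C)C
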